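**Retrosynthetic overview**

1. The target is a 9,13-epidioxy labdane: a ring A/B trans-decalin (2α-OH, 6α-OH, 19-OH, C8 exo-methylene) whose 1,2-dioxane is spiro at C9 and at C13 of a γ-lactone. Last disconnections: silyl ethers; lactone to a C13-spiro cyclobutanone (Baeyer–Villiger ring expansion, sets C13); C8=C17 to a C17 iodide.
2. Key disconnection: both dioxane bonds, C12–C13 and O–C9, in one tethered formal [3+3] annulation of a C9 spiro-cyclopropane (C9, C11, C12) with a cyclobutanone-derived silylperoxy methyl ketal (C13–O–O), the peroxide silicon being tied through a disiloxane to O19.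
3. Feature that makes this possible: C9 is a fully substituted ring-B carbon carrying both the O–O unit and the C11–C12 bridge of the dioxane, so C9/C11/C12 is a ring-opened cyclopropane and C13–O–O a ketone plus H2O2. The axial C19 hydroxymethyl of ring A lies on the β-face, 1,3-diaxial to C20 and next to C9, the face on which the C9–O bond must form.
4. The decalin comes from 2-methylcyclohexane-1,3-dione by Robinson annulation with a β-keto ester enone (C19 as ester), deconjugative C4 methylation and double hydroboration of a 2,5-diene (sets C2, C5, C6). The C9 ketone then gives C17 (enolate alkylation) and the cyclopropane (methylenation, Simmons–Smith).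
5. Ring order: ring B (from the dione) → ring A → cyclopropane → 1,2-dioxane (key step, cyclopropane opened) → γ-lactone (cyclobutanone expanded).

Key step: step 18

Remark on numbering: labdane numbering is used (C17 on C8, C18/C19 on C4, C20 on C10); α is the face opposite to C20.
Assumption: methyl 3-oxopent-4-enoate (2) and 3-oxocyclobutyl acetate (19) are taken as commercial. Compounds 21–27 are carried as cis/trans mixtures at the oxygen-bearing cyclobutane carbon, which becomes the carbonyl carbon of 28.

**Route**

Step 1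
Reactants: 1 2-methylcyclohexane-1,3-dione; 2 methyl 3-oxopent-4-enoate
Product: 4 methyl (4aS)-4a-methyl-2,5-dioxo-2,3,4,4a,5,6,7,8-octahydronaphthalene-1-carboxylate, via triketo ester 3 (not isolated)
Conditions: Et3N (1 mol %), EtOAc, rt; then L-phenylalanine (1 equiv), (1S)-(+)-10-camphorsulfonic acid (0.5 equiv), DMF, 50 °C
Reagents that add atoms: none
Why: Michael addition followed by an amino-acid-mediated intramolecular aldol condensation of Hajos–Parrish type (Robinson annulation), in which the enamine of the side-chain ketone should select one of the two enantiotopic ring carbonyls and so set C10 as S.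

Step 2
Reactants: 4 enone ester
Product: 5 C9 ethylene ketal of the enone ester
Conditions: ethylene glycol, p-TsOH (catalytic), 4 Å molecular sieves, rt
Reagents that add atoms: ethylene glycol OCCO
Why: Acid-catalysed ketalisation should take the saturated C9 ketone much faster than the carbonyl of the vinylogous β-keto ester.

Step 3
Reactants: 5 ketal enone ester
Product: 6 Δ5 3-keto ester with 4α-methyl and 4β-CO2Me
Conditions: KOtBu, tBuOH/THF, 0 °C; MeI
Reagents that add atoms: iodomethane CI
Why: Deconjugative alkylation of the extended enolate should put the methyl group on C4 from the α-face, anti to the angular C10 methyl, so that the ester ends axial (β, C19) and the alkene moves to C5–C6.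

Step 4
Reactants: 6 Δ5 keto ester
Product: 7 C2–C3 enol triflate
Conditions: KN(SiMe3)2, PhNTf2, THF, −78 °C
Reagents that add atoms: N-phenylbis(trifluoromethanesulfonimide) O=S(=O)(N(c1ccccc1)S(=O)(=O)C(F)(F)F)C(F)(F)F
Why: Deprotonation can only occur at C2 because C4 is quaternary, and O-sulfonylation of the enolate gives the enol triflate.

Step 5
Reactants: 7 enol triflate
Product: 8 2,5-diene ester
Conditions: Pd(OAc)2 (5 mol %), PPh3, HCO2H, Bu3N, DMF, 60 °C
Reagents that add atoms: none
Why: Palladium-catalysed formate reduction of an enol triflate (oxidative addition to zerovalent palladium, hydride transfer from formate, reductive elimination) should leave both alkenes in place.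

Step 6
Reactants: 8 2,5-diene ester
Product: 10 2α,6α-diol with 5α-H, via bis-borane adduct 9 (not isolated)
Conditions: BH3·THF (excess), THF, 0 °C → rt; then NaOH, H2O2, 0 °C
Reagents that add atoms: borane–tetrahydrofuran [BH3-][O+]1CCCC1 (boron, present in 9 only); hydrogen peroxide OO
Why: Hydroboration–oxidation should occur on the α-face of both alkenes because the β-face is covered by the axial C10 methyl and the axial C4 ester, boron going to C2 (C3 is neopentyl) and to C6 (anti-Markovnikov), so that syn addition sets 2α-OH, 5α-H (trans ring fusion) and 6α-OH while the hindered ester survives.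

Step 7
Reactants: 10 diol ketal
Product: 11 2α,6α-dihydroxy 9-ketone
Conditions: HCl (1 M aqueous, catalytic), THF, rt
Reagents that add atoms: water O
Why: Acid-catalysed hydrolysis of the dioxolane unmasks the C9 ketone.

Step 8
Reactants: 11 keto diol
Product: 12 2α,6α-bis(tert-butyldimethylsilyl) ether
Conditions: TBSOTf, 2,6-lutidine, CH2Cl2, −78 → 0 °C
Reagents that add atoms: tert-butyldimethylsilyl trifluoromethanesulfonate CC(C)(C)[Si](C)(C)OS(=O)(=O)C(F)(F)F
Why: A silyl triflate with a hindered pyridine base should silylate both secondary alcohols, including the hindered 6α-OH.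

Step 9
Reactants: 12 bis-silyl ketone
Product: 13 8α-(benzyloxymethyl) ketone (8β-H)
Conditions: LiN(iPr)2, THF, −78 °C; benzyl chloromethyl ether, −78 → −20 °C
Reagents that add atoms: benzyl chloromethyl ether ClCOCc1ccccc1
Why: The ketone can enolise only toward C8, and enolate alkylation installs C17, the enolisable C8 centre settling as the equatorial (α) epimer.

Step 10
Reactants: 13 benzyloxymethyl ketone
Product: 14 C9 exocyclic alkene (C9=C11)
Conditions: Zn, CH2Br2, TiCl4, THF/CH2Cl2, 0 °C → rt
Reagents that add atoms: dibromomethane BrCBr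
Why: The non-basic zinc–titanium methylene reagent (Takai–Lombardo methylenation) should olefinate the hindered, enolisable ketone without β-elimination of the benzyloxy group or epimerisation at C8.

Step 11
Reactants: 14 exocyclic alkene
Product: 15 C9 spiro-cyclopropane (C9, C11, C12)
Conditions: Et2Zn, CH2I2, CH2Cl2, 0 °C → rt
Reagents that add atoms: diiodomethane ICI
Why: Simmons–Smith cyclopropanation of the 1,1-disubstituted alkene, assisted by the homoallylic ether oxygen, gives the spiro[2.5]octane unit, in which C9 is not a stereocentre.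

Step 12
Reactants: 15 cyclopropane benzyl ether
Product: 16 C17 alcohol
Conditions: H2 (1 atm), Pd/C, EtOAc, rt
Reagents that add atoms: none
Why: Hydrogenolysis of the benzyl ether should proceed without opening the unactivated cyclopropane.

Step 13
Reactants: 16 C17 alcohol
Product: 17 C17 iodide
Conditions: I2, PPh3, imidazole, CH2Cl2, 0 °C → rt
Reagents that add atoms: iodine II
Why: Appel-type iodination converts the primary alcohol into the iodide that later serves as the leaving group for the exocyclic alkene.

Step 14
Reactants: 17 iodo ester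
Product: 18 C19 alcohol
Conditions: iBu2AlH, CH2Cl2, −78 → 0 °C; aqueous potassium sodium tartrate
Reagents that add atoms: none
Why: Hydride reduction of the hindered ester frees O19 as the only hydroxyl group, and the primary iodide should not be attacked by the aluminium hydride at low temperature.

Step 15
Reactants: 19 3-oxocyclobutyl acetate
Product: 20 3-methylenecyclobutyl acetate
Conditions: Zn, CH2Br2, TiCl4, THF/CH2Cl2, 0 °C → rt
Reagents that add atoms: dibromomethane BrCBr
Why: Takai–Lombardo methylenation converts the ketone chemoselectively in the presence of the acetate.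

Step 16
Reactants: 20 3-methylenecyclobutyl acetate
Product: 21 3-hydroperoxy-3-methoxycyclobutyl acetate
Conditions: O3, CH2Cl2/MeOH (4:1), −78 °C; N2 purge; concentration below 0 °C
Reagents that add atoms: ozone [O-][O+]=O; methanol CO
Why: Ozonolysis of the 1,1-disubstituted alkene in methanol traps the cyclobutanone carbonyl oxide (Criegee intermediate) as the α-methoxy hydroperoxide.

Step 17
Reactants: 18 C19 alcohol; 21 hydroperoxy ketal
Product: 23 O19-tethered silylperoxy ketal, via chlorodisiloxanyl ether 22 (not isolated)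
Conditions: 1,3-dichloro-1,1,3,3-tetraisopropyldisiloxane, imidazole, CH2Cl2, 0 °C; then 21, Et3N, DMAP (catalytic), −20 °C
Reagents that add atoms: 1,3-dichloro-1,1,3,3-tetraisopropyldisiloxane CC(C)[Si](Cl)(C(C)C)O[Si](Cl)(C(C)C)C(C)C
Why: Stepwise silylation, first of the neopentyl alcohol with one Si–Cl and then of the hydroperoxide with the other (silyl ether and silyl peroxide formation), ties the peroxy ketal to O19.

Step 18
Reactants: 23 O19-tethered silylperoxy ketal
Product: 25 C9,C13-dispiro 1,2-dioxane iodide, via annulated silyl triflate 24 (not isolated)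
Conditions: TMSOTf (1.1 equiv), 2,6-di-tert-butyl-4-methylpyridine (0.2 equiv), CH2Cl2 (0.002 M), −78 °C; then MeOH, Et3N
Reagents that add atoms: trimethylsilyl trifluoromethanesulfonate C[Si](C)(C)OS(=O)(=O)C(F)(F)F (triflate, present in 24 only); methanol CO (methoxy group on silicon)
Why: Proposed new method: TMSOTf ionises the methoxy ketal to a C13 carbenium ion stabilised by the silylperoxy oxygen (a peroxycarbenium ion), which the disiloxane from O19 holds over the β-face so that it attacks the peripheral, equatorial CH2 of the strained spiro-cyclopropane; the C9–C12 σ bond opens to give the C12–C13 bond and a tertiary C9 cation, which the silylated peroxide oxygen captures with loss of the silyl group (as silyl triflate 24, then capped by methanol) to give the O–C9 bond. The closest known reaction type is the Lewis-acid-mediated [3+2] annulation of silylperoxy ketals with 1,1-disubstituted alkenes to 1,2-dioxolanes (alkene attack on the peroxycarbenium ion, then capture of the cation by the silyl peroxide), extended here from a π bond to a cyclopropane σ bond as a formal [3+3] annulation driven by release of ring strain. The 1,2-dioxane is closed in the six-membered mode by the peroxide oxygen at the C9 cation after the tethered C–C bond formation, and the macrocycle that contains the tether is opened again when silicon leaves, so the dioxane is the only new ring. C9 is the only new stereocentre and is controlled by the tether: the disiloxane starts at the axial C19 oxygen, which is 1,3-diaxial to C20 on the β-face, and cannot reach the α-face, so oxygen should enter β (equatorial) and the untouched axial CH2 should stay as C11 on the α-face. The step needs chemoselectivity for the cyclopropane, secured by the absence of any alkene (C8=C17 is masked as the iodide), regioselective opening toward the tertiary C9 cation, which has no second capture site, and capture faster than 1,2-shift or proton loss, secured by the pre-organised intramolecular nucleophile at −78 °C under high dilution.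

Step 19
Reactants: 25 dioxane iodide
Product: 26 8(17)-exocyclic alkene
Conditions: DBU, toluene, 80 °C
Reagents that add atoms: none
Why: In this E2 dehydroiodination H-8 is the only β-hydrogen, so only the C8=C17 exocyclic alkene can form.

Step 20
Reactants: 26 exocyclic alkene acetate
Product: 27 cyclobutanol
Conditions: K2CO3 (0.2 equiv), MeOH, 0 °C → rt
Reagents that add atoms: none
Why: Base-catalysed transesterification removes the acetate, and the di-tertiary peroxide has no α-hydrogen for base-induced fragmentation.

Step 21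
Reactants: 27 cyclobutanol
Product: 28 C13-spiro cyclobutanone
Conditions: Dess–Martin periodinane, pyridine, CH2Cl2, 0 °C → rt
Reagents that add atoms: none
Why: Dess–Martin oxidation of the secondary cyclobutanol gives the cyclobutanone and removes the cis/trans isomerism, leaving C13 prochiral.

Step 22
Reactants: 28 cyclobutanone
Product: 29 γ-lactone (bis-silyl, O19-disiloxanyl protected target)
Conditions: chiral BINOL-derived phosphoric acid (10 mol %), 30% aqueous H2O2, CHCl3, −40 °C
Reagents that add atoms: hydrogen peroxide OO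
Why: Catalyst-controlled Baeyer–Villiger desymmetrisation of the prochiral 3,3-disubstituted cyclobutanone, in which the chiral acid should select which of the two diastereotopic methylene groups migrates and so set C13, while hydrogen peroxide leaves the exocyclic alkene untouched.

Step 23
Reactants: 29 protected lactone
Product: 30 target (CNP0262224.1)
Conditions: HF·pyridine, pyridine, THF, 0 °C → rt
Reagents that add atoms: none
Why: Fluoride-mediated cleavage of the two silyl ethers and of the disiloxanyl ether should give the triol without touching the lactone, the peroxide or the alkene.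

**Compound list**

1 | 2-methylcyclohexane-1,3-dione | CC1C(=O)CCCC1=O | starting material
2 | methyl 3-oxopent-4-enoate | C=CC(=O)CC(=O)OC | starting material
3 | methyl 5-(1-methyl-2,6-dioxocyclohexyl)-3-oxopentanoate | COC(=O)CC(=O)CCC1(C)C(=O)CCCC1=O | intermediate
4 | methyl (4aS)-4a-methyl-2,5-dioxo-2,3,4,4a,5,6,7,8-octahydronaphthalene-1-carboxylate (C3 and C9 ketones, C4=C5, ester on C4) | C1CCC2=C(C(=O)OC)C(=O)CC[C@]2(C)C1=O | intermediate
5 | C9 ethylene ketal of 4 | C1CCC2=C(C(=O)OC)C(=O)CC[C@]2(C)C13OCCO3 | intermediate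
6 | Δ5 3-ketone, 4α-methyl, 4β-CO2Me (C19), C9 ketal | C1CC=C2[C@@](C)(C(=O)OC)C(=O)CC[C@]2(C)C13OCCO3 | intermediate
7 | C2–C3 enol triflate of 6 | C1CC=C2[C@@](C)(C(=O)OC)C(OS(=O)(=O)C(F)(F)F)=CC[C@]2(C)C13OCCO3 | intermediate
8 | 2,5-diene, C19 methyl ester, C9 ketal | C1CC=C2[C@@](C)(C(=O)OC)C=CC[C@]2(C)C13OCCO3 | intermediate
9 | 2α,6α-bis(boryl) adduct of 8 (5α-H) | C1C[C@H](B)[C@H]2[C@@](C)(C(=O)OC)C[C@H](B)C[C@]2(C)C13OCCO3 | intermediate
10 | 2α,6α-diol, 5α-H, C19 methyl ester, C9 ketal | C1C[C@H](O)[C@H]2[C@@](C)(C(=O)OC)C[C@H](O)C[C@]2(C)C13OCCO3 | intermediate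
11 | 2α,6α-dihydroxy 9-ketone, C19 methyl ester | C1C[C@H](O)[C@H]2[C@@](C)(C(=O)OC)C[C@H](O)C[C@]2(C)C1=O | intermediate
12 | 2α,6α-bis(TBS ether) 9-ketone | C1C[C@H](O[Si](C)(C)C(C)(C)C)[C@H]2[C@@](C)(C(=O)OC)C[C@H](O[Si](C)(C)C(C)(C)C)C[C@]2(C)C1=O | intermediate
13 | 8α-(benzyloxymethyl) 9-ketone (8β-H) | C(OCc3ccccc3)[C@@H]1C[C@H](O[Si](C)(C)C(C)(C)C)[C@H]2[C@@](C)(C(=O)OC)C[C@H](O[Si](C)(C)C(C)(C)C)C[C@]2(C)C1=O | intermediate
14 | C9=C11 exocyclic alkene | C(OCc3ccccc3)[C@@H]1C[C@H](O[Si](C)(C)C(C)(C)C)[C@H]2[C@@](C)(C(=O)OC)C[C@H](O[Si](C)(C)C(C)(C)C)C[C@]2(C)C1=C | intermediate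
15 | C9 spiro-cyclopropane, C17 benzyl ether | C(OCc3ccccc3)[C@@H]1C[C@H](O[Si](C)(C)C(C)(C)C)[C@H]2[C@@](C)(C(=O)OC)C[C@H](O[Si](C)(C)C(C)(C)C)C[C@]2(C)C13CC3 | intermediate
16 | C9 spiro-cyclopropane, C17 alcohol | OC[C@@H]1C[C@H](O[Si](C)(C)C(C)(C)C)[C@H]2[C@@](C)(C(=O)OC)C[C@H](O[Si](C)(C)C(C)(C)C)C[C@]2(C)C13CC3 | intermediate
17 | C9 spiro-cyclopropane, C17 iodide, C19 ester | IC[C@@H]1C[C@H](O[Si](C)(C)C(C)(C)C)[C@H]2[C@@](C)(C(=O)OC)C[C@H](O[Si](C)(C)C(C)(C)C)C[C@]2(C)C13CC3 | intermediate
18 | C9 spiro-cyclopropane, C17 iodide, C19 alcohol | IC[C@@H]1C[C@H](O[Si](C)(C)C(C)(C)C)[C@H]2[C@@](C)(CO)C[C@H](O[Si](C)(C)C(C)(C)C)C[C@]2(C)C13CC3 | intermediate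
19 | 3-oxocyclobutyl acetate | CC(=O)OC1CC(=O)C1 | starting material
20 | 3-methylenecyclobutyl acetate | CC(=O)OC1CC(=C)C1 | intermediate
21 | 3-hydroperoxy-3-methoxycyclobutyl acetate (cis/trans) | CC(=O)OC1CC(OC)(OO)C1 | intermediate
22 | O19 (3-chloro-1,1,3,3-tetraisopropyldisiloxanyl) ether of 18 | IC[C@@H]1C[C@H](O[Si](C)(C)C(C)(C)C)[C@H]2[C@@](C)(CO[Si](C(C)C)(C(C)C)O[Si](Cl)(C(C)C)C(C)C)C[C@H](O[Si](C)(C)C(C)(C)C)C[C@]2(C)C13CC3 | intermediate
23 | O19-disiloxane-tethered silylperoxy methyl ketal | IC[C@@H]1C[C@H](O[Si](C)(C)C(C)(C)C)[C@H]2[C@@](C)(CO[Si](C(C)C)(C(C)C)O[Si](C(C)C)(C(C)C)OOC4(OC)CC(OC(C)=O)C4)C[C@H](O[Si](C)(C)C(C)(C)C)C[C@]2(C)C13CC3 | intermediate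
24 | annulated dioxane with O19 disiloxanyl triflate | IC[C@@H]1C[C@H](O[Si](C)(C)C(C)(C)C)[C@H]2[C@@](C)(CO[Si](C(C)C)(C(C)C)O[Si](C(C)C)(C(C)C)OS(=O)(=O)C(F)(F)F)C[C@H](O[Si](C)(C)C(C)(C)C)C[C@]2(C)[C@]12CCC3(CC(OC(C)=O)C3)OO2 | intermediate
25 | dispiro 1,2-dioxane (9β-O, C11 α), C17 iodide, cyclobutyl acetate, O19 methoxydisiloxanyl ether | IC[C@@H]1C[C@H](O[Si](C)(C)C(C)(C)C)[C@H]2[C@@](C)(CO[Si](C(C)C)(C(C)C)O[Si](C(C)C)(C(C)C)OC)C[C@H](O[Si](C)(C)C(C)(C)C)C[C@]2(C)[C@]12CCC3(CC(OC(C)=O)C3)OO2 | intermediate
26 | 8(17)-exocyclic alkene, cyclobutyl acetate | C=C1C[C@H](O[Si](C)(C)C(C)(C)C)[C@H]2[C@@](C)(CO[Si](C(C)C)(C(C)C)O[Si](C(C)C)(C(C)C)OC)C[C@H](O[Si](C)(C)C(C)(C)C)C[C@]2(C)[C@]12CCC3(CC(OC(C)=O)C3)OO2 | intermediate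
27 | cyclobutanol | C=C1C[C@H](O[Si](C)(C)C(C)(C)C)[C@H]2[C@@](C)(CO[Si](C(C)C)(C(C)C)O[Si](C(C)C)(C(C)C)OC)C[C@H](O[Si](C)(C)C(C)(C)C)C[C@]2(C)[C@]12CCC3(CC(O)C3)OO2 | intermediate
28 | C13-spiro cyclobutanone | C=C1C[C@H](O[Si](C)(C)C(C)(C)C)[C@H]2[C@@](C)(CO[Si](C(C)C)(C(C)C)O[Si](C(C)C)(C(C)C)OC)C[C@H](O[Si](C)(C)C(C)(C)C)C[C@]2(C)[C@]12CCC3(CC(=O)C3)OO2 | intermediate
29 | 15,16-olide, 2,6-bis(TBS), O19 methoxydisiloxanyl ether | C=C1C[C@H](O[Si](C)(C)C(C)(C)C)[C@H]2[C@@](C)(CO[Si](C(C)C)(C(C)C)O[Si](C(C)C)(C(C)C)OC)C[C@H](O[Si](C)(C)C(C)(C)C)C[C@]2(C)[C@]12CC[C@]3(COC(=O)C3)OO2 | intermediate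
30 | CNP0262224.1 | C=C1C[C@H](O)[C@H]2[C@@](C)(CO)C[C@H](O)C[C@]2(C)[C@]12CC[C@]1(COC(=O)C1)OO2 | target

**Step count and risks**

Total: 23 steps. Longest linear sequence: 21 steps (steps 1–14 and 17–23); steps 15–16 make the C13 fragment.

Most likely to fail:

1. Step 18 (Proposed new method). The cyclopropane σ bond may be too weak a nucleophile for the peroxycarbenium ion; the cyclobutyl peroxy ketal may undergo Criegee-type ring expansion instead of ionising; the C9 cation may suffer 1,2-shift or proton loss before capture.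

2. Step 22. The catalyst may discriminate poorly between the two diastereotopic methylene groups in the migration step, giving low selectivity at C13. Fallback setting out from 28 and coming back at 29: uncatalysed Baeyer–Villiger oxidation (H2O2, hexafluoroisopropanol) should give 29 together with its C13 epimer F1. After chromatographic separation, F1 is recycled by equilibration with catalytic DBU, which epimerises C13 through reversible β-elimination and re-addition of the peroxide at the lactone β-carbon, and 29 is separated again.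

3. Step 10. Carbonyl olefination may fail at the hindered, enolisable C9 ketone (enolisation, β-elimination of the benzyloxy group). Fallback setting out from 13 and coming back at 14: Peterson olefination, in which Me3SiCH2Li with CeCl3 adds to the ketone from the α-face to give the β-hydroxysilane F2, and KH in THF then eliminates it to 14.

**Further compounds**

F1 | step 22 | C13 epimer of 29 | C=C1C[C@H](O[Si](C)(C)C(C)(C)C)[C@H]2[C@@](C)(CO[Si](C(C)C)(C(C)C)O[Si](C(C)C)(C(C)C)OC)C[C@H](O[Si](C)(C)C(C)(C)C)C[C@]2(C)[C@]12CC[C@@]3(COC(=O)C3)OO2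
F2 | step 10 | 9β-hydroxy 9α-(trimethylsilylmethyl) adduct of 13 | C(OCc3ccccc3)[C@@H]1C[C@H](O[Si](C)(C)C(C)(C)C)[C@H]2[C@@](C)(C(=O)OC)C[C@H](O[Si](C)(C)C(C)(C)C)C[C@]2(C)[C@]1(O)C[Si](C)(C)C
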